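**Retrosynthetic overview**

1. The strategy rests on ring A (O1, C2=O, C3=C4, C5–O-acyl, C6 bearing the side chain C7–C13), the only ring. Oxygen on C2 and on C5 with the C3=C4 alkene between them is the pattern a 2-substituted furan gives on two-electron oxidation, so ring A is closed (O1–C2 bond) by an anodic Achmatowicz ring expansion of the C6 2-furyl carbinol.
2. After the ring expansion: methyl glycoside, Luche reduction (C5, trans to C6), esterification of the C5 oxygen with the bis-silylated (2E,4E,6R)-dienoic acid (acyl chain C1′–C8′), acetal hydrolysis, oxidation to the lactone, desilylation.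
3. Furyl carbinol: 2-furyllithium plus the C6 aldehyde, then oxidation and Ru-catalysed asymmetric transfer hydrogenation (C6).
4. C6–C13 aldehyde: lipase desymmetrisation of meso-2,4-dimethylpentane-1,5-diol (C7, C9); Negishi coupling at C10–C11 with a (Z)-3-iodobut-2-enol unit; Sharpless epoxidation and reductive opening of the epoxy iodide (C11 and the C12=C13 vinyl group).
5. Dienoic acid: Evans dienolate alkylation (C6′), cross-metathesis with methacrolein (C4′=C5′), Horner–Wadsworth–Emmons olefination (C2′=C3′).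

Key step: step 16

Remark (assumption): Amano lipase AK is taken to acetylate the hydroxymethyl group on the (S)-configured carbon of the meso diol, which is what the (7S,9R) configuration requires. Atom numbers are those of the target as defined in the overview.

**Route**

Step 1
Reactants: 1 cis-2,4-dimethylglutaric anhydride (meso)
Product: 2 meso-(2R,4S)-2,4-dimethylpentane-1,5-diol
Conditions: LiAlH4, THF, 0 °C to reflux; Fieser work-up
Reagents that add atoms: none
Why: LiAlH4 reduction of both anhydride carbonyls to primary alcohols; the stereocentres are not involved, so the cis (meso) relationship of the methyl groups is kept.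

Step 2
Reactants: 2 meso-(2R,4S)-2,4-dimethylpentane-1,5-diol
Product: 3 [(2S,4R)-5-hydroxy-2,4-dimethylpentyl] acetate
Conditions: Amano lipase AK, vinyl acetate, THF, 23 °C
Reagents that add atoms: vinyl acetate CC(=O)OC=C
Why: Enzymatic desymmetrisation of a meso diol by irreversible lipase transesterification acylates one of the two enantiotopic hydroxymethyl groups, which fixes C7 as (S) and C9 as (R) in one operation.

Step 3
Reactants: 3 [(2S,4R)-5-hydroxy-2,4-dimethylpentyl] acetate
Product: 4 [(2S,4R)-5-iodo-2,4-dimethylpentyl] acetate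
Conditions: I2, PPh3, imidazole, CH2Cl2, 0 °C
Reagents that add atoms: iodine II
Why: Appel-type iodination converts the free primary alcohol into the C10 iodide by SN2 displacement under conditions that leave the acetate and both stereocentres untouched.

Step 4
Reactants: 5 but-2-yn-1-ol
Product: 7 (Z)-3-iodobut-2-en-1-ol, via sodium alkenylalanate 6 (not isolated)
Conditions: NaAlH2(OCH2CH2OMe)2, THF, 0 to 23 °C; EtOAc; then I2, −78 to 0 °C
Reagents that add atoms: iodine II
Why: Hydroxyl-directed trans-hydroalumination of the propargylic alcohol places aluminium on C3 in the cyclic alanate 6, and iodinolysis with retention gives the (Z)-iodoalkene, the geometry being fixed by the five-membered alanate.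

Step 5
Reactants: 7 (Z)-3-iodobut-2-en-1-ol
Product: 8 (Z)-(3-iodobut-2-enyloxy)trimethylsilane
Conditions: Me3SiCl, Et3N, CH2Cl2, 0 °C
Reagents that add atoms: chlorotrimethylsilane C[Si](C)(C)Cl
Why: Standard silylation masks the acidic hydroxyl so that it cannot protonate the organozinc reagent in step 6.

Step 6
Reactants: 4 [(2S,4R)-5-iodo-2,4-dimethylpentyl] acetate; 8 (Z)-(3-iodobut-2-enyloxy)trimethylsilane
Product: 11 [(2S,4R,6Z)-8-hydroxy-2,4,6-trimethyloct-6-en-1-yl] acetate, via alkylzinc iodide 9 (not isolated), via trimethylsilyl ether 10 (not isolated)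
Conditions: Zn dust, LiCl, THF, 40 °C; then 8, Pd(OAc)2 (2 mol%), SPhos (4 mol%), THF, 23 °C; then 10% aq. citric acid, MeOH, 23 °C
Reagents that add atoms: none
Why: LiCl-assisted zinc insertion into the primary C10–I bond tolerates the acetate, and Negishi cross-coupling of alkylzinc 9 with the alkenyl iodide forms the C10–C11 bond with retention of the Z geometry; the mild acid work-up removes the trimethylsilyl group.

Step 7
Reactants: 11 [(2S,4R,6Z)-8-hydroxy-2,4,6-trimethyloct-6-en-1-yl] acetate
Product: 12 [(2S,4R)-5-[(2S,3R)-3-(hydroxymethyl)-2-methyloxiran-2-yl]-2,4-dimethylpentyl] acetate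
Conditions: Ti(OiPr)4 (10 mol%), D-(−)-diisopropyl tartrate (12 mol%), t-BuOOH, 4 Å molecular sieves, CH2Cl2, −20 °C
Reagents that add atoms: tert-butyl hydroperoxide CC(C)(C)OO
Why: Katsuki–Sharpless asymmetric epoxidation; with the D-(−)-tartrate the titanium-bound peroxide is delivered to the face of the (Z)-allylic alcohol that makes C11 (S) and C12 (R) by reagent control, independent of the remote C7 and C9 centres.

Step 8
Reactants: 12 [(2S,4R)-5-[(2S,3R)-3-(hydroxymethyl)-2-methyloxiran-2-yl]-2,4-dimethylpentyl] acetate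
Product: 13 [(2S,4R)-5-[(2S,3S)-3-(iodomethyl)-2-methyloxiran-2-yl]-2,4-dimethylpentyl] acetate
Conditions: I2, PPh3, imidazole, Et2O/MeCN (3:1), 0 °C
Reagents that add atoms: iodine II
Why: Appel-type iodination of the primary epoxy alcohol, buffered by imidazole so that the epoxide is not opened.

Step 9
Reactants: 13 [(2S,4R)-5-[(2S,3S)-3-(iodomethyl)-2-methyloxiran-2-yl]-2,4-dimethylpentyl] acetate
Product: 14 [(2S,4R,6S)-6-hydroxy-2,4,6-trimethyloct-7-en-1-yl] acetate
Conditions: Zn dust, EtOH, 78 °C
Reagents that add atoms: none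
Why: Reductive opening of a 2,3-epoxy iodide: zinc inserts into the C13–I bond and β-elimination cleaves only the C12–O bond, so the C11 configuration passes unchanged into the tertiary allylic alcohol and the C12=C13 vinyl group is formed.

Step 10
Reactants: 14 [(2S,4R,6S)-6-hydroxy-2,4,6-trimethyloct-7-en-1-yl] acetate
Product: 15 [(2S,4R,6S)-2,4,6-trimethyl-6-(triethylsilyloxy)oct-7-en-1-yl] acetate
Conditions: Et3SiOTf, 2,6-lutidine, CH2Cl2, −78 to 0 °C
Reagents that add atoms: triethylsilyl trifluoromethanesulfonate CC[Si](CC)(CC)OS(=O)(=O)C(F)(F)F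
Why: Silylation of the hindered tertiary alcohol with the silyl triflate; the triethylsilyl ether withstands the basic and organometallic steps ahead and is removed with the other silyl groups at the end.

Step 11
Reactants: 15 [(2S,4R,6S)-2,4,6-trimethyl-6-(triethylsilyloxy)oct-7-en-1-yl] acetate
Product: 16 (2S,4R,6S)-2,4,6-trimethyl-6-(triethylsilyloxy)oct-7-en-1-ol
Conditions: K2CO3, MeOH, 23 °C
Reagents that add atoms: none
Why: Base-catalysed methanolysis (transesterification) of the primary acetate; the tertiary silyl ether is stable to K2CO3 in methanol.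

Step 12
Reactants: 16 (2S,4R,6S)-2,4,6-trimethyl-6-(triethylsilyloxy)oct-7-en-1-ol
Product: 17 (2S,4R,6S)-2,4,6-trimethyl-6-(triethylsilyloxy)oct-7-enal
Conditions: Dess–Martin periodinane, NaHCO3, CH2Cl2, 0 to 23 °C
Reagents that add atoms: none
Why: Dess–Martin oxidation gives the α-branched aldehyde under buffered, non-enolising conditions so that C7 is not epimerised; the aldehyde is used at once.

Step 13
Reactants: 17 (2S,4R,6S)-2,4,6-trimethyl-6-(triethylsilyloxy)oct-7-enal; 18 furan
Product: 20 (2S,4R,6S)-1-(furan-2-yl)-2,4,6-trimethyl-6-(triethylsilyloxy)oct-7-en-1-ol (mixture of C1 epimers), via 2-furyllithium 19 (not isolated)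
Conditions: furan, n-BuLi, THF, 0 °C; then 17, −78 °C
Reagents that add atoms: none
Why: Lithiation of furan at C2 and 1,2-addition of 2-furyllithium to the aldehyde forms the C5–C6 bond; Felkin–Anh control should favour the wanted (6R) epimer but is not relied on, because both epimers are converged in steps 14 and 15.

Step 14
Reactants: 20 (2S,4R,6S)-1-(furan-2-yl)-2,4,6-trimethyl-6-(triethylsilyloxy)oct-7-en-1-ol (mixture of C1 epimers)
Product: 21 (2S,4R,6S)-1-(furan-2-yl)-2,4,6-trimethyl-6-(triethylsilyloxy)oct-7-en-1-one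
Conditions: Dess–Martin periodinane, NaHCO3, CH2Cl2, 0 to 23 °C
Reagents that add atoms: none
Why: Dess–Martin oxidation of the furyl carbinol removes the undefined C6 centre and gives the 2-acylfuran without enolisation toward C7 under the buffered conditions.

Step 15
Reactants: 21 (2S,4R,6S)-1-(furan-2-yl)-2,4,6-trimethyl-6-(triethylsilyloxy)oct-7-en-1-one
Product: 22 (1R,2S,4R,6S)-1-(furan-2-yl)-2,4,6-trimethyl-6-(triethylsilyloxy)oct-7-en-1-ol
Conditions: RuCl(p-cymene)[(R,R)-TsDPEN] (2 mol%), HCO2Na, cetyltrimethylammonium bromide, H2O/CH2Cl2, 23 °C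
Reagents that add atoms: none
Why: Noyori-type asymmetric transfer hydrogenation of the heteroaryl ketone; the (R,R)-catalyst delivers hydride to the carbonyl face that gives the (R)-carbinol (the sense known for aryl and 2-furyl ketones), setting C6 by catalyst control against the opposite intrinsic Felkin–Anh preference of the C7-branched ketone.

Step 16
Reactants: 22 (1R,2S,4R,6S)-1-(furan-2-yl)-2,4,6-trimethyl-6-(triethylsilyloxy)oct-7-en-1-ol
Product: 25 (2R)-6-hydroxy-2-[(2S,4R,6S)-4,6-dimethyl-6-(triethylsilyloxy)oct-7-en-2-yl]-2H-pyran-3(6H)-one (anomeric mixture), via dimethoxydihydrofuran 23 (not isolated), via (Z)-4-oxoenal 24 (not isolated)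
Conditions: undivided cell, graphite anode, Pt cathode, Et4NOTs (0.1 M), MeOH, −10 °C, constant current, 2.2 F/mol; then TsOH·H2O (5 mol%), THF/H2O (4:1), 0 °C
Reagents that add atoms: water O (methanol, CO, enters 23 only and is released again on hydrolysis)
Why: Two-electron anodic oxidation of the furan in methanol gives the furan radical cation, which takes up methanol twice to give the bis-acetal 23; dilute acid then unmasks the (Z)-4-oxoenal 24, whose aldehyde carbon (C2) is captured by the C6 hydroxyl. This is the Achmatowicz rearrangement of a 2-furyl carbinol in its electrochemical form (anodic 2,5-dimethoxylation, then acid), a known reaction type. Ring A closes by 6-exo-trig hemiacetalisation with formation of the O1–C2 bond; the furan oxygen ends as the C5 ketone oxygen and C3=C4 is the former furan C3–C4 bond, cis because of its ring origin. The only new stereocentre is the hemiacetal carbon C2, which is uncontrolled and irrelevant because it later becomes the lactone carbonyl, while C6 is not touched and keeps the (R) configuration set in step 15. The step needs chemoselectivity for the furan over the C12=C13 vinyl group and survival of the tertiary silyl ether: the first follows from the much lower oxidation potential of the alkylfuran under halide-free electrolysis, the second from the short exposure to catalytic acid at 0 °C.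

Step 17
Reactants: 25 (2R)-6-hydroxy-2-[(2S,4R,6S)-4,6-dimethyl-6-(triethylsilyloxy)oct-7-en-2-yl]-2H-pyran-3(6H)-one (anomeric mixture)
Product: 26 (2R)-6-methoxy-2-[(2S,4R,6S)-4,6-dimethyl-6-(triethylsilyloxy)oct-7-en-2-yl]-2H-pyran-3(6H)-one (anomeric mixture)
Conditions: MeI, Ag2O, CH2Cl2, 23 °C, dark
Reagents that add atoms: iodomethane CI
Why: Purdie O-methylation of the hemiacetal under neutral conditions gives the methyl glycoside without exposing the tertiary silyl ether or the enone to acid; the anomeric mixture is of no consequence because this carbon becomes the lactone carbonyl.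

Step 18
Reactants: 26 (2R)-6-methoxy-2-[(2S,4R,6S)-4,6-dimethyl-6-(triethylsilyloxy)oct-7-en-2-yl]-2H-pyran-3(6H)-one (anomeric mixture)
Product: 27 (2R,3S)-6-methoxy-2-[(2S,4R,6S)-4,6-dimethyl-6-(triethylsilyloxy)oct-7-en-2-yl]-3,6-dihydro-2H-pyran-3-ol (anomeric mixture)
Conditions: NaBH4, CeCl3·7H2O, MeOH, −78 °C
Reagents that add atoms: none
Why: Luche 1,2-reduction of the enone; axial hydride delivery to the half-chair in which the C6 side chain is pseudo-equatorial gives the pseudo-equatorial C5 alcohol trans to the side chain, so C5 (S) is set by substrate control from C6.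

Step 19
Reactants: 28 (R)-4-benzyloxazolidin-2-one; 29 (E)-but-2-enoyl chloride
Product: 31 (4R)-4-benzyl-3-[(2E)-but-2-enoyl]oxazolidin-2-one, via lithium oxazolidinide 30 (not isolated)
Conditions: n-BuLi, THF, −78 °C; then 29, −78 to 0 °C
Reagents that add atoms: none
Why: N-Acylation of the lithiated oxazolidinone with the acid chloride at low temperature.

Step 20
Reactants: 31 (4R)-4-benzyl-3-[(2E)-but-2-enoyl]oxazolidin-2-one; 32 tert-butyl bromoacetate
Product: 34 tert-butyl (3R)-3-[(4R)-4-benzyl-2-oxooxazolidine-3-carbonyl]pent-4-enoate, via sodium dienolate 33 (not isolated)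
Conditions: NaN(SiMe3)2, THF, −78 °C; then 32, −78 °C
Reagents that add atoms: none
Why: Evans asymmetric alkylation; γ-deprotonation gives the chelated (Z)-dienolate 33, which is alkylated at the α-carbon on the face opposite the benzyl group, deconjugating the alkene and setting the future C6′ as (R) by auxiliary control.

Step 21
Reactants: 34 tert-butyl (3R)-3-[(4R)-4-benzyl-2-oxooxazolidine-3-carbonyl]pent-4-enoate
Product: 35 (2R)-2-ethenylbutane-1,4-diol
Conditions: LiAlH4, THF, 0 °C
Reagents that add atoms: none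
Why: LiAlH4 reduces the imide carbonyl (releasing the auxiliary) and the tert-butyl ester to the two primary alcohols without touching the allylic stereocentre.

Step 22
Reactants: 35 (2R)-2-ethenylbutane-1,4-diol
Product: 36 (2R)-1,4-bis(tert-butyldimethylsilyloxy)-2-ethenylbutane
Conditions: t-BuMe2SiCl, imidazole, DMF, 23 °C
Reagents that add atoms: tert-butyldimethylsilyl chloride CC(C)(C)[Si](C)(C)Cl
Why: Standard silylation of both primary alcohols.

Step 23
Reactants: 36 (2R)-1,4-bis(tert-butyldimethylsilyloxy)-2-ethenylbutane; 37 methacrolein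
Product: 38 (2E,4R)-6-(tert-butyldimethylsilyloxy)-4-[(tert-butyldimethylsilyloxy)methyl]-2-methylhex-2-enal
Conditions: second-generation Hoveyda–Grubbs catalyst (5 mol%), methacrolein (10 equiv), CH2Cl2, 40 °C
Reagents that add atoms: none
Why: Olefin cross-metathesis of the terminal alkene with excess methacrolein forms the C4′=C5′ bond as the trisubstituted enal, the thermodynamically preferred (E) isomer being expected, without touching the allylic stereocentre.

Step 24
Reactants: 38 (2E,4R)-6-(tert-butyldimethylsilyloxy)-4-[(tert-butyldimethylsilyloxy)methyl]-2-methylhex-2-enal; 39 triethyl phosphonoacetate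
Product: 40 ethyl (2E,4E,6R)-8-(tert-butyldimethylsilyloxy)-6-[(tert-butyldimethylsilyloxy)methyl]-4-methylocta-2,4-dienoate
Conditions: LiCl, DBU, MeCN, 23 °C
Reagents that add atoms: none
Why: Horner–Wadsworth–Emmons olefination of the enal under mild LiCl/amine conditions gives the (2E) ester and completes the (2E,4E)-diene.

Step 25
Reactants: 40 ethyl (2E,4E,6R)-8-(tert-butyldimethylsilyloxy)-6-[(tert-butyldimethylsilyloxy)methyl]-4-methylocta-2,4-dienoate
Product: 41 (2E,4E,6R)-8-(tert-butyldimethylsilyloxy)-6-[(tert-butyldimethylsilyloxy)methyl]-4-methylocta-2,4-dienoic acid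
Conditions: LiOH, THF/MeOH/H2O, 23 °C; then 0.5 M aq. HCl to pH 4
Reagents that add atoms: lithium hydroxide [Li+].[OH-]
Why: Saponification of the ethyl ester; primary tert-butyldimethylsilyl ethers are stable to LiOH at room temperature.

Step 26
Reactants: 27 (2R,3S)-6-methoxy-2-[(2S,4R,6S)-4,6-dimethyl-6-(triethylsilyloxy)oct-7-en-2-yl]-3,6-dihydro-2H-pyran-3-ol (anomeric mixture); 41 (2E,4E,6R)-8-(tert-butyldimethylsilyloxy)-6-[(tert-butyldimethylsilyloxy)methyl]-4-methylocta-2,4-dienoic acid
Product: 43 (2R,3S)-6-methoxy-2-[(2S,4R,6S)-4,6-dimethyl-6-(triethylsilyloxy)oct-7-en-2-yl]-3,6-dihydro-2H-pyran-3-yl (2E,4E,6R)-8-(tert-butyldimethylsilyloxy)-6-[(tert-butyldimethylsilyloxy)methyl]-4-methylocta-2,4-dienoate (anomeric mixture), via mixed anhydride 42 (not isolated)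
Conditions: 2,4,6-trichlorobenzoyl chloride, Et3N, toluene, 23 °C; then 27, DMAP, toluene, 23 °C
Reagents that add atoms: none
Why: Yamaguchi esterification; the mixed anhydride 42 acylates the secondary allylic C5 hydroxyl, the only free hydroxyl present, under DMAP catalysis with retention at C5.

Step 27
Reactants: 43 methyl acetal ester (anomeric mixture)
Product: 44 (2R,3S)-6-hydroxy-2-[(2S,4R,6S)-4,6-dimethyl-6-(triethylsilyloxy)oct-7-en-2-yl]-3,6-dihydro-2H-pyran-3-yl (2E,4E,6R)-8-(tert-butyldimethylsilyloxy)-6-[(tert-butyldimethylsilyloxy)methyl]-4-methylocta-2,4-dienoate (anomeric mixture)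
Conditions: PPTS, acetone/H2O (9:1), 40 °C
Reagents that add atoms: water O
Why: Acid-catalysed hydrolysis of the allylic methyl acetal through the allyl-stabilised oxocarbenium ion; partial loss of silyl groups would be harmless because they are removed in step 29.

Step 28
Reactants: 44 lactol ester (anomeric mixture)
Product: 45 (2R,3S)-2-[(2S,4R,6S)-4,6-dimethyl-6-(triethylsilyloxy)oct-7-en-2-yl]-6-oxo-3,6-dihydro-2H-pyran-3-yl (2E,4E,6R)-8-(tert-butyldimethylsilyloxy)-6-[(tert-butyldimethylsilyloxy)methyl]-4-methylocta-2,4-dienoate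
Conditions: MnO2, CH2Cl2, 23 °C
Reagents that add atoms: none
Why: MnO2 oxidises the allylic lactol selectively to the α,β-unsaturated δ-lactone (allylic oxidation), completing ring A at the C2 carbonyl.

Step 29
Reactants: 45 tris-silylated lactone
Product: 46 (2R,3S)-2-[(2S,4R,6S)-6-hydroxy-4,6-dimethyloct-7-en-2-yl]-6-oxo-3,6-dihydro-2H-pyran-3-yl (2E,4E,6R)-8-hydroxy-6-(hydroxymethyl)-4-methylocta-2,4-dienoate (CNP0227568.4)
Conditions: HF·pyridine, pyridine, THF, 0 to 23 °C
Reagents that add atoms: none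
Why: Fluoride-mediated global desilylation under buffered, non-basic conditions removes the tertiary triethylsilyl and both primary tert-butyldimethylsilyl groups without acyl migration or β-elimination of the C5 acyloxy group.

**Compound list**

1 | cis-2,4-dimethylglutaric anhydride (meso) | C[C@@H]1C[C@H](C)C(=O)OC1=O | starting material
2 | meso-(2R,4S)-2,4-dimethylpentane-1,5-diol | OC[C@H](C)C[C@H](C)CO | intermediate
3 | [(2S,4R)-5-hydroxy-2,4-dimethylpentyl] acetate | OC[C@H](C)C[C@H](C)COC(C)=O | intermediate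
4 | [(2S,4R)-5-iodo-2,4-dimethylpentyl] acetate | IC[C@H](C)C[C@H](C)COC(C)=O | intermediate
5 | but-2-yn-1-ol | CC#CCO | starting material
6 | sodium 2,2-bis(2-methoxyethoxy)-3-methyl-2,5-dihydro-1,2-oxaluminol-2-uide (cyclic alkenylalanate) | [Na+].CC1=CCO[Al-]1(OCCOC)OCCOC | intermediate
7 | (Z)-3-iodobut-2-en-1-ol | C/C(I)=C/CO | intermediate
8 | (Z)-(3-iodobut-2-enyloxy)trimethylsilane | C/C(I)=C/CO[Si](C)(C)C | intermediate
9 | [(2R,4S)-5-acetoxy-2,4-dimethylpentyl]zinc iodide | I[Zn]C[C@H](C)C[C@H](C)COC(C)=O | intermediate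
10 | [(2S,4R,6Z)-2,4,6-trimethyl-8-(trimethylsilyloxy)oct-6-en-1-yl] acetate | C[Si](C)(C)OC/C=C(/C)C[C@H](C)C[C@H](C)COC(C)=O | intermediate
11 | [(2S,4R,6Z)-8-hydroxy-2,4,6-trimethyloct-6-en-1-yl] acetate | OC/C=C(/C)C[C@H](C)C[C@H](C)COC(C)=O | intermediate
12 | [(2S,4R)-5-[(2S,3R)-3-(hydroxymethyl)-2-methyloxiran-2-yl]-2,4-dimethylpentyl] acetate | OC[C@H]1O[C@@]1(C)C[C@H](C)C[C@H](C)COC(C)=O | intermediate
13 | [(2S,4R)-5-[(2S,3S)-3-(iodomethyl)-2-methyloxiran-2-yl]-2,4-dimethylpentyl] acetate | IC[C@H]1O[C@@]1(C)C[C@H](C)C[C@H](C)COC(C)=O | intermediate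
14 | [(2S,4R,6S)-6-hydroxy-2,4,6-trimethyloct-7-en-1-yl] acetate | C=C[C@@](C)(O)C[C@H](C)C[C@H](C)COC(C)=O | intermediate
15 | [(2S,4R,6S)-2,4,6-trimethyl-6-(triethylsilyloxy)oct-7-en-1-yl] acetate | C=C[C@@](C)(O[Si](CC)(CC)CC)C[C@H](C)C[C@H](C)COC(C)=O | intermediate
16 | (2S,4R,6S)-2,4,6-trimethyl-6-(triethylsilyloxy)oct-7-en-1-ol | C=C[C@@](C)(O[Si](CC)(CC)CC)C[C@H](C)C[C@H](C)CO | intermediate
17 | (2S,4R,6S)-2,4,6-trimethyl-6-(triethylsilyloxy)oct-7-enal | C=C[C@@](C)(O[Si](CC)(CC)CC)C[C@H](C)C[C@H](C)C=O | intermediate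
18 | furan | c1ccoc1 | starting material
19 | 2-furyllithium | [Li]c1ccco1 | intermediate
20 | (2S,4R,6S)-1-(furan-2-yl)-2,4,6-trimethyl-6-(triethylsilyloxy)oct-7-en-1-ol, mixture of C1 epimers | C=C[C@@](C)(O[Si](CC)(CC)CC)C[C@H](C)C[C@H](C)C(O)c1ccco1 | intermediate
21 | (2S,4R,6S)-1-(furan-2-yl)-2,4,6-trimethyl-6-(triethylsilyloxy)oct-7-en-1-one | C=C[C@@](C)(O[Si](CC)(CC)CC)C[C@H](C)C[C@H](C)C(=O)c1ccco1 | intermediate
22 | (1R,2S,4R,6S)-1-(furan-2-yl)-2,4,6-trimethyl-6-(triethylsilyloxy)oct-7-en-1-ol (key-step precursor) | C=C[C@@](C)(O[Si](CC)(CC)CC)C[C@H](C)C[C@H](C)[C@@H](O)c1ccco1 | intermediate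
23 | (1R,2S,4R,6S)-1-(2,5-dimethoxy-2,5-dihydrofuran-2-yl)-2,4,6-trimethyl-6-(triethylsilyloxy)oct-7-en-1-ol, mixture of acetal isomers | C=C[C@@](C)(O[Si](CC)(CC)CC)C[C@H](C)C[C@H](C)[C@@H](O)C1(OC)C=CC(OC)O1 | intermediate
24 | (2Z,5R,6S,8R,10S)-5-hydroxy-6,8,10-trimethyl-4-oxo-10-(triethylsilyloxy)dodeca-2,11-dienal | C=C[C@@](C)(O[Si](CC)(CC)CC)C[C@H](C)C[C@H](C)[C@@H](O)C(=O)/C=C\C=O | intermediate
25 | (2R)-6-hydroxy-2-[(2S,4R,6S)-4,6-dimethyl-6-(triethylsilyloxy)oct-7-en-2-yl]-2H-pyran-3(6H)-one, anomeric mixture (key-step product) | C=C[C@@](C)(O[Si](CC)(CC)CC)C[C@H](C)C[C@H](C)[C@H]1OC(O)C=CC1=O | intermediate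
26 | (2R)-6-methoxy-2-[(2S,4R,6S)-4,6-dimethyl-6-(triethylsilyloxy)oct-7-en-2-yl]-2H-pyran-3(6H)-one, anomeric mixture | C=C[C@@](C)(O[Si](CC)(CC)CC)C[C@H](C)C[C@H](C)[C@H]1OC(OC)C=CC1=O | intermediate
27 | (2R,3S)-6-methoxy-2-[(2S,4R,6S)-4,6-dimethyl-6-(triethylsilyloxy)oct-7-en-2-yl]-3,6-dihydro-2H-pyran-3-ol, anomeric mixture | C=C[C@@](C)(O[Si](CC)(CC)CC)C[C@H](C)C[C@H](C)[C@H]1OC(OC)C=C[C@@H]1O | intermediate
28 | (R)-4-benzyloxazolidin-2-one | O=C1N[C@H](Cc2ccccc2)CO1 | starting material
29 | (E)-but-2-enoyl chloride | C/C=C/C(Cl)=O | starting material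
30 | lithium (R)-4-benzyl-2-oxooxazolidin-3-ide | [Li]N1[C@H](Cc2ccccc2)COC1=O | intermediate
31 | (4R)-4-benzyl-3-[(2E)-but-2-enoyl]oxazolidin-2-one | C/C=C/C(=O)N1[C@H](Cc2ccccc2)COC1=O | intermediate
32 | tert-butyl bromoacetate | BrCC(=O)OC(C)(C)C | starting material
33 | sodium (Z)-dienolate of 31 | [Na+].C=C/C=C(\[O-])N1[C@H](Cc2ccccc2)COC1=O | intermediate
34 | tert-butyl (3R)-3-[(4R)-4-benzyl-2-oxooxazolidine-3-carbonyl]pent-4-enoate | C=C[C@H](C(=O)N1[C@H](Cc2ccccc2)COC1=O)CC(=O)OC(C)(C)C | intermediate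
35 | (2R)-2-ethenylbutane-1,4-diol | C=C[C@H](CO)CCO | intermediate
36 | (2R)-1,4-bis(tert-butyldimethylsilyloxy)-2-ethenylbutane | C=C[C@H](CO[Si](C)(C)C(C)(C)C)CCO[Si](C)(C)C(C)(C)C | intermediate
37 | methacrolein | C=C(C)C=O | starting material
38 | (2E,4R)-6-(tert-butyldimethylsilyloxy)-4-[(tert-butyldimethylsilyloxy)methyl]-2-methylhex-2-enal | O=C/C(C)=C/[C@H](CO[Si](C)(C)C(C)(C)C)CCO[Si](C)(C)C(C)(C)C | intermediate
39 | triethyl phosphonoacetate | CCOC(=O)CP(=O)(OCC)OCC | starting material
40 | ethyl (2E,4E,6R)-8-(tert-butyldimethylsilyloxy)-6-[(tert-butyldimethylsilyloxy)methyl]-4-methylocta-2,4-dienoate | CCOC(=O)/C=C/C(C)=C/[C@H](CO[Si](C)(C)C(C)(C)C)CCO[Si](C)(C)C(C)(C)C | intermediate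
41 | (2E,4E,6R)-8-(tert-butyldimethylsilyloxy)-6-[(tert-butyldimethylsilyloxy)methyl]-4-methylocta-2,4-dienoic acid | OC(=O)/C=C/C(C)=C/[C@H](CO[Si](C)(C)C(C)(C)C)CCO[Si](C)(C)C(C)(C)C | intermediate
42 | mixed anhydride of 41 with 2,4,6-trichlorobenzoic acid | O=C(OC(=O)c1c(Cl)cc(Cl)cc1Cl)/C=C/C(C)=C/[C@H](CO[Si](C)(C)C(C)(C)C)CCO[Si](C)(C)C(C)(C)C | intermediate
43 | (2R,3S)-6-methoxy-2-[(2S,4R,6S)-4,6-dimethyl-6-(triethylsilyloxy)oct-7-en-2-yl]-3,6-dihydro-2H-pyran-3-yl ester of acid 41, anomeric mixture | C=C[C@@](C)(O[Si](CC)(CC)CC)C[C@H](C)C[C@H](C)[C@H]1OC(OC)C=C[C@@H]1OC(=O)/C=C/C(C)=C/[C@H](CO[Si](C)(C)C(C)(C)C)CCO[Si](C)(C)C(C)(C)C | intermediate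
44 | (2R,3S)-6-hydroxy-2-[(2S,4R,6S)-4,6-dimethyl-6-(triethylsilyloxy)oct-7-en-2-yl]-3,6-dihydro-2H-pyran-3-yl ester of acid 41, anomeric mixture | C=C[C@@](C)(O[Si](CC)(CC)CC)C[C@H](C)C[C@H](C)[C@H]1OC(O)C=C[C@@H]1OC(=O)/C=C/C(C)=C/[C@H](CO[Si](C)(C)C(C)(C)C)CCO[Si](C)(C)C(C)(C)C | intermediate
45 | (2R,3S)-2-[(2S,4R,6S)-4,6-dimethyl-6-(triethylsilyloxy)oct-7-en-2-yl]-6-oxo-3,6-dihydro-2H-pyran-3-yl ester of acid 41 | C=C[C@@](C)(O[Si](CC)(CC)CC)C[C@H](C)C[C@H](C)[C@H]1OC(=O)C=C[C@@H]1OC(=O)/C=C/C(C)=C/[C@H](CO[Si](C)(C)C(C)(C)C)CCO[Si](C)(C)C(C)(C)C | intermediate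
46 | (2R,3S)-2-[(2S,4R,6S)-6-hydroxy-4,6-dimethyloct-7-en-2-yl]-6-oxo-3,6-dihydro-2H-pyran-3-yl (2E,4E,6R)-8-hydroxy-6-(hydroxymethyl)-4-methylocta-2,4-dienoate (CNP0227568.4) | C=C[C@@](C)(O)C[C@H](C)C[C@H](C)[C@H]1OC(=O)C=C[C@@H]1OC(=O)/C=C/C(C)=C/[C@H](CO)CCO | target

**Step count and risks**

Total step count: 29.
Longest linear sequence: 20 steps (steps 1–3, 6–18 and 26–29).

Steps most likely to fail:

1. Step 16 (key step). What may go wrong: over-oxidation at the anode or electrode passivation that leaves furan unconverted, and loss of the tertiary triethylsilyl ether with allylic ionisation at C11 during the acid unmasking of the bis-acetal. The fallback sets out from 22 and comes back at 25 in one operation. It replaces electron transfer by hydroxyl-directed oxygen transfer: VO(acac)2 (catalytic) and t-BuOOH in CH2Cl2 at 0 °C. The C6 hydroxyl binds vanadium and delivers the peroxide oxygen to the adjacent furan double bond, and the resulting ene-dione closes to the pyranone under neutral conditions with no acid step. The C12=C13 vinyl group has no free allylic hydroxyl (it is silylated) and should not be epoxidised. This fallback makes no new compound, F0.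

2. Step 15. What may go wrong: poor facial selectivity, because the catalyst has to override the Felkin–Anh bias of the C7-branched ketone, or slow turnover at the hindered carbonyl. The fallback sets out from 20 and comes back at 22. It relies on substrate control plus inversion instead of catalyst control. The epimers of 20 are separated by chromatography; the Felkin–Anh-favoured (1R) epimer is 22 itself. The remaining (1S)-carbinol F1 is inverted by Mitsunobu reaction (4-nitrobenzoic acid, PPh3, DIAD, toluene, 0 °C) to the (1R) 4-nitrobenzoate F2, which is methanolysed (K2CO3, MeOH, 23 °C) to 22.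

3. Step 23. What may go wrong: slow or incomplete cross-metathesis at the allylically branched terminal alkene, with competing self-metathesis of methacrolein or double-bond migration. The fallback sets out from 36 and comes back at 38. The vinyl group is cleaved by ozonolysis (O3, CH2Cl2, −78 °C; then PPh3) to (2S)-4-(tert-butyldimethylsilyloxy)-2-[(tert-butyldimethylsilyloxy)methyl]butanal F3. This aldehyde is used at once in a Wittig olefination with the stabilised, non-basic ylide Ph3P=C(CH3)CHO (toluene, 80 °C), which should give the (E)-enal 38 with little risk of epimerisation.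

Further compounds
F0 | step 16 | none | none
F1 | step 15 | (1S,2S,4R,6S)-1-(furan-2-yl)-2,4,6-trimethyl-6-(triethylsilyloxy)oct-7-en-1-ol | C=C[C@@](C)(O[Si](CC)(CC)CC)C[C@H](C)C[C@H](C)[C@H](O)c1ccco1
F2 | step 15 | (1R,2S,4R,6S)-1-(furan-2-yl)-2,4,6-trimethyl-6-(triethylsilyloxy)oct-7-en-1-yl 4-nitrobenzoate | C=C[C@@](C)(O[Si](CC)(CC)CC)C[C@H](C)C[C@H](C)[C@@H](OC(=O)c1ccc(cc1)[N+](=O)[O-])c1ccco1
F3 | step 23 | (2S)-4-(tert-butyldimethylsilyloxy)-2-[(tert-butyldimethylsilyloxy)methyl]butanal | O=C[C@H](CO[Si](C)(C)C(C)(C)C)CCO[Si](C)(C)C(C)(C)C
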